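**Retrosynthetic overview**
1. Target ⇐ acidolysis of a tert-butyl ester / bis-silyl ether with spontaneous 12,6-lactonisation (lactone ring formed last) ⇐ acylation of the C8 alcohol with bought (R)-2-methylbutanoic acid.
2. Ten-membered carbocycle (formed first) ⇐ C7–C8 bond by a chromium-catalysed electroreductive intramolecular Barbier (Nozaki–Hiyama–Kishi-type) allylation of a bromo aldehyde; this step sets C7 and C8 under control of C6.
3. Bromo aldehyde ⇐ C1=C10 by cross-metathesis of a terminal alkene with methyl 2-methylidene-4-oxobutanoate; Z-allylic bromide ⇐ Baylis–Hillman adduct of an α-silyloxy aldehyde with tert-butyl acrylate.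
4. α-Silyloxy aldehyde ⇐ (R)-γ-(hydroxymethyl)-γ-butyrolactone: C6 is bought, C4 comes from trans-selective lactone enolate alkylation, lactone reduction gives C15.

Assumption: 1, 3, 10, 13 and 20 are bought (1 is the D-glutamic-acid-derived lactone); TES = triethylsilyl, TBS = tert-butyldimethylsilyl; labels C1–C15 are the germacrane positions of the target (ring C1–C10 with C1=C10, C11–C13 on C7, C14 on C10, C15 on C4).

**Route**

Step 1
Reactants: 1 (5R)-5-(hydroxymethyl)dihydrofuran-2(3H)-one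
Product: 2 (5R)-5-{[(triethylsilyl)oxy]methyl}dihydrofuran-2(3H)-one
Conditions: Et3SiCl, imidazole, CH2Cl2, 0 °C
Reagents that add atoms: chlorotriethylsilane CC[Si](CC)(CC)Cl
Why: Silyl ether formation on the primary alcohol; TES is chosen because a primary TES ether can later be oxidised directly to the aldehyde while TBS ethers survive, and no stereocentre is touched.

Step 2
Reactants: 2 (5R)-5-{[(triethylsilyl)oxy]methyl}dihydrofuran-2(3H)-one; 3 4-iodobut-1-ene
Product: 5 (3S,5R)-3-(but-3-en-1-yl)-5-{[(triethylsilyl)oxy]methyl}dihydrofuran-2(3H)-one, via lithium enolate 4 (not isolated)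
Conditions: LiN(iPr)2, THF, −78 °C; then 3, DMPU, −78 → −30 °C
Reagents that add atoms: none
Why: Lactone enolate alkylation (SN2) takes place on the face anti to the C5 substituent, which sets the new centre (C4 of the target, S) trans to the bought centre; the minor cis isomer is removed by chromatography.

Step 3
Reactants: 5 (3S,5R)-3-(but-3-en-1-yl)-5-{[(triethylsilyl)oxy]methyl}dihydrofuran-2(3H)-one
Product: 6 (2S,4R)-2-(but-3-en-1-yl)-5-[(triethylsilyl)oxy]pentane-1,4-diol
Conditions: LiAlH4, THF, 0 °C; H2O/NaOH work-up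
Reagents that add atoms: none
Why: Hydride reduction of the lactone gives the 1,4-diol (C15–OH and C6–OH) without touching the stereocentres, the silyl ether or the alkene.

Step 4
Reactants: 6 (2S,4R)-2-(but-3-en-1-yl)-5-[(triethylsilyl)oxy]pentane-1,4-diol
Product: 7 (2S,4R)-2-(but-3-en-1-yl)-1,4-bis[(tert-butyldimethylsilyl)oxy]-5-[(triethylsilyl)oxy]pentane
Conditions: tBuMe2SiCl, imidazole, DMF, 25 → 40 °C
Reagents that add atoms: tert-butyldimethylsilyl chloride CC(C)(C)[Si](C)(C)Cl
Why: Silyl ether formation on both hydroxyls; the bulky, non-chelating silyloxy group on C6 is needed later for facial control.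

Step 5
Reactants: 7 (2S,4R)-2-(but-3-en-1-yl)-1,4-bis[(tert-butyldimethylsilyl)oxy]-5-[(triethylsilyl)oxy]pentane
Product: 9 (2R,4S)-4-(but-3-en-1-yl)-2,5-bis[(tert-butyldimethylsilyl)oxy]pentanal, via alkoxysulfonium chloride 8 (not isolated)
Conditions: (COCl)2, DMSO, CH2Cl2, −78 → −40 °C; then Et3N, −78 → 0 °C
Reagents that add atoms: none
Why: Swern oxidation in which the chlorosulfonium reagent cleaves the primary TES ether directly to the alkoxysulfonium salt (known selective oxidative desilylation; primary and secondary TBS ethers are inert at low temperature), and the α-silyloxy aldehyde is not epimerised under these conditions.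

Step 6
Reactants: 9 (2R,4S)-4-(but-3-en-1-yl)-2,5-bis[(tert-butyldimethylsilyl)oxy]pentanal; 10 tert-butyl prop-2-enoate
Product: 11 tert-butyl (3RS,4R,6S)-4-[(tert-butyldimethylsilyl)oxy]-6-{[(tert-butyldimethylsilyl)oxy]methyl}-3-hydroxy-2-methylidenedec-9-enoate
Conditions: DABCO (1 equiv), 10 (10 equiv), 1,4-dioxane/H2O 2:1, 25 °C, 3 d
Reagents that add atoms: none
Why: Morita–Baylis–Hillman reaction of an activated α-silyloxy aldehyde (aqueous dioxane speeds up the slow tert-butyl acrylate); the new carbinol centre forms as a mixture that is erased in step 7.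

Step 7
Reactants: 11 tert-butyl (3RS,4R,6S)-4-[(tert-butyldimethylsilyl)oxy]-6-{[(tert-butyldimethylsilyl)oxy]methyl}-3-hydroxy-2-methylidenedec-9-enoate
Product: 12 tert-butyl (2Z,4R,6S)-2-(bromomethyl)-4-[(tert-butyldimethylsilyl)oxy]-6-{[(tert-butyldimethylsilyl)oxy]methyl}deca-2,9-dienoate
Conditions: NBS, Me2S, CH2Cl2, 0 → 25 °C
Reagents that add atoms: N-bromosuccinimide O=C1CCC(=O)N1Br
Why: SN2′ bromination of the Baylis–Hillman alcohol through its alkoxysulfonium salt (Corey–Kim-type activation) gives the thermodynamically preferred Z-2-(bromomethyl)enoate (C6 cis to CH2Br) and removes the C7 carbinol centre.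

Step 8
Reactants: 13 methyl 4,4-dimethoxybutanoate
Product: 15 methyl 4,4-dimethoxy-2-methylidenebutanoate, via sodium formyl enolate 14 (not isolated)
Conditions: NaH, HCO2Me, THF, 0 → 25 °C; then (CH2O)n, 60 °C
Reagents that add atoms: formaldehyde C=O
Why: Claisen formylation followed by aldol addition to formaldehyde and loss of formate (deformylative α-methylenation) turns the ester α-CH2 into the acrylate.

Step 9
Reactants: 15 methyl 4,4-dimethoxy-2-methylidenebutanoate
Product: 16 methyl 2-methylidene-4-oxobutanoate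
Conditions: Amberlyst 15, acetone/H2O 20:1, 25 °C; used at once
Reagents that add atoms: water O
Why: Mild acid-catalysed acetal hydrolysis; the β,γ-unsaturated aldehyde is used immediately so that it cannot isomerise into conjugation.

Step 10
Reactants: 12 tert-butyl (2Z,4R,6S)-2-(bromomethyl)-4-[(tert-butyldimethylsilyl)oxy]-6-{[(tert-butyldimethylsilyl)oxy]methyl}deca-2,9-dienoate; 16 methyl 2-methylidene-4-oxobutanoate
Product: 17 tert-butyl (2Z,4R,6S,9E)-2-(bromomethyl)-4-[(tert-butyldimethylsilyl)oxy]-6-{[(tert-butyldimethylsilyl)oxy]methyl}-10-(methoxycarbonyl)-12-oxododeca-2,9-dienoate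
Conditions: second-generation Hoveyda–Grubbs catalyst RuCl2(SIMes)(=CH-C6H4-2-OiPr) (10 mol %), 16 (5 equiv), 1,4-benzoquinone (20 mol %), CH2Cl2, 40 °C
Reagents that add atoms: none
Why: Olefin cross-metathesis of a terminal alkene with a 2-substituted acrylate (itaconate type) gives the trisubstituted enoate with the new chain trans to CO2Me (E, thermodynamic), while the Z-bromomethyl enoate is too hindered and electron-poor to react.

Step 11
Reactants: 17 tert-butyl (2Z,4R,6S,9E)-2-(bromomethyl)-4-[(tert-butyldimethylsilyl)oxy]-6-{[(tert-butyldimethylsilyl)oxy]methyl}-10-(methoxycarbonyl)-12-oxododeca-2,9-dienoate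
Product: 19 methyl (1E,5S,7R,8R,9R)-8-[3-(tert-butoxy)-3-oxoprop-1-en-2-yl]-7-[(tert-butyldimethylsilyl)oxy]-5-{[(tert-butyldimethylsilyl)oxy]methyl}-9-hydroxycyclodec-1-ene-1-carboxylate, via allylchromium dichloride 18 (not isolated)
Conditions: CrCl2 (20 mol %), nBu4NBr (0.1 M), DMF, undivided cell, Al anode, Ni-foam cathode, 3 mA constant current (2.2 F/mol), 17 added over 10 h to 2 mM, 25 °C; aq NH4Cl
Reagents that add atoms: none
Why: Proposed new method: a chromium-catalysed electroreductive intramolecular Barbier (Nozaki–Hiyama–Kishi-type) allylation that closes the ten-membered ring, in which divalent chromium turns the allylic bromide into allylchromium 18 (trivalent chromium), the cathode returns the chromium to the divalent state and Al3+ from the anode takes over the alkoxide, so the nucleophile is made only as fast as current flows and stays dilute; the closest known reactions are stoichiometric CrCl2 macro-allylations to ten-membered germacrane rings and chromium-catalysed electroreductive intermolecular allylations and Nozaki–Hiyama–Kishi couplings, neither shown for a γ-oxygenated 2-(alkoxycarbonyl)allyl bromide closing a medium ring; C7 and C8 are set in a Zimmerman–Traxler chair with the Z-configured C6 substituent axial (7,8-syn) and with the aldehyde adding to the face of C7 anti to the C6 silyloxy group in the A(1,3)-minimised conformer (6,7-anti), and the tert-butyl ester keeps the C8 alkoxide from lactonising.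

Step 12
Reactants: 19 methyl (1E,5S,7R,8R,9R)-8-[3-(tert-butoxy)-3-oxoprop-1-en-2-yl]-7-[(tert-butyldimethylsilyl)oxy]-5-{[(tert-butyldimethylsilyl)oxy]methyl}-9-hydroxycyclodec-1-ene-1-carboxylate; 20 (2R)-2-methylbutanoic acid
Product: 21 methyl (1E,5S,7R,8R,9R)-8-[3-(tert-butoxy)-3-oxoprop-1-en-2-yl]-7-[(tert-butyldimethylsilyl)oxy]-5-{[(tert-butyldimethylsilyl)oxy]methyl}-9-{[(2R)-2-methylbutanoyl]oxy}cyclodec-1-ene-1-carboxylate
Conditions: 20 (3 equiv), DCC, DMAP, CH2Cl2, 0 → 25 °C
Reagents that add atoms: none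
Why: Steglich esterification of the only free hydroxyl; the bought acid stereocentre is kept because no ketene-forming base is used.

Step 13
Reactants: 21 methyl (1E,5S,7R,8R,9R)-8-[3-(tert-butoxy)-3-oxoprop-1-en-2-yl]-7-[(tert-butyldimethylsilyl)oxy]-5-{[(tert-butyldimethylsilyl)oxy]methyl}-9-{[(2R)-2-methylbutanoyl]oxy}cyclodec-1-ene-1-carboxylate
Product: 23 CNP0141952.4 methyl (1(10)E,4S,6R,7S,8R)-15-hydroxy-8-{[(2R)-2-methylbutanoyl]oxy}germacra-1(10),11(13)-dien-12,6-olid-14-oate, via seco hydroxy acid 22 (not isolated)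
Conditions: CF3CO2H/CH2Cl2/H2O 9:9:1, 0 → 25 °C; then aq NaHCO3
Reagents that add atoms: none
Why: Acidolysis removes the tert-butyl ester and both TBS ethers, and the freed γ-hydroxy acid lactonises onto O6 (O8 is acylated), giving the trans-fused α-methylene-γ-butyrolactone with all stereocentres unchanged.

**Compound list**
1 | (5R)-5-(hydroxymethyl)dihydrofuran-2(3H)-one | O=C1CC[C@H](CO)O1 | starting material
2 | (5R)-5-{[(triethylsilyl)oxy]methyl}dihydrofuran-2(3H)-one | O=C1CC[C@H](CO[Si](CC)(CC)CC)O1 | intermediate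
3 | 4-iodobut-1-ene | C=CCCI | starting material
4 | lithium enolate of 2 (lithium (5R)-5-{[(triethylsilyl)oxy]methyl}-4,5-dihydrofuran-2-olate) | [Li]OC1=CC[C@H](CO[Si](CC)(CC)CC)O1 | intermediate (not isolated)
5 | (3S,5R)-3-(but-3-en-1-yl)-5-{[(triethylsilyl)oxy]methyl}dihydrofuran-2(3H)-one | O=C1[C@@H](CCC=C)C[C@H](CO[Si](CC)(CC)CC)O1 | intermediate
6 | (2S,4R)-2-(but-3-en-1-yl)-5-[(triethylsilyl)oxy]pentane-1,4-diol | OC[C@@H](CCC=C)C[C@@H](O)CO[Si](CC)(CC)CC | intermediate
7 | (2S,4R)-2-(but-3-en-1-yl)-1,4-bis[(tert-butyldimethylsilyl)oxy]-5-[(triethylsilyl)oxy]pentane | CC(C)(C)[Si](C)(C)OC[C@@H](CCC=C)C[C@@H](O[Si](C)(C)C(C)(C)C)CO[Si](CC)(CC)CC | intermediate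
8 | {[(2R,4S)-4-(but-3-en-1-yl)-2,5-bis[(tert-butyldimethylsilyl)oxy]pentyl]oxy}dimethylsulfonium chloride | C[S+](C)OC[C@H](O[Si](C)(C)C(C)(C)C)C[C@@H](CO[Si](C)(C)C(C)(C)C)CCC=C.[Cl-] | intermediate (not isolated)
9 | (2R,4S)-4-(but-3-en-1-yl)-2,5-bis[(tert-butyldimethylsilyl)oxy]pentanal | O=C[C@H](O[Si](C)(C)C(C)(C)C)C[C@@H](CO[Si](C)(C)C(C)(C)C)CCC=C | intermediate
10 | tert-butyl prop-2-enoate | C=CC(=O)OC(C)(C)C | starting material
11 | tert-butyl (3RS,4R,6S)-4-[(tert-butyldimethylsilyl)oxy]-6-{[(tert-butyldimethylsilyl)oxy]methyl}-3-hydroxy-2-methylidenedec-9-enoate | C=C(C(=O)OC(C)(C)C)C(O)[C@H](O[Si](C)(C)C(C)(C)C)C[C@@H](CO[Si](C)(C)C(C)(C)C)CCC=C | intermediate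
12 | tert-butyl (2Z,4R,6S)-2-(bromomethyl)-4-[(tert-butyldimethylsilyl)oxy]-6-{[(tert-butyldimethylsilyl)oxy]methyl}deca-2,9-dienoate | BrC/C(C(=O)OC(C)(C)C)=C\[C@H](O[Si](C)(C)C(C)(C)C)C[C@@H](CO[Si](C)(C)C(C)(C)C)CCC=C | intermediate
13 | methyl 4,4-dimethoxybutanoate | COC(=O)CCC(OC)OC | starting material
14 | sodium enolate of methyl 2-formyl-4,4-dimethoxybutanoate | [Na+].[O-]C=C(CC(OC)OC)C(=O)OC | intermediate (not isolated)
15 | methyl 4,4-dimethoxy-2-methylidenebutanoate | C=C(CC(OC)OC)C(=O)OC | intermediate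
16 | methyl 2-methylidene-4-oxobutanoate | C=C(CC=O)C(=O)OC | intermediate
17 | tert-butyl (2Z,4R,6S,9E)-2-(bromomethyl)-4-[(tert-butyldimethylsilyl)oxy]-6-{[(tert-butyldimethylsilyl)oxy]methyl}-10-(methoxycarbonyl)-12-oxododeca-2,9-dienoate | BrC/C(C(=O)OC(C)(C)C)=C\[C@H](O[Si](C)(C)C(C)(C)C)C[C@@H](CO[Si](C)(C)C(C)(C)C)CC/C=C(/C(=O)OC)CC=O | intermediate
18 | allylchromium dichloride from 17 (CrCl2 on C13 in place of Br, trivalent chromium) | Cl[Cr](Cl)C/C(C(=O)OC(C)(C)C)=C\[C@H](O[Si](C)(C)C(C)(C)C)C[C@@H](CO[Si](C)(C)C(C)(C)C)CC/C=C(/C(=O)OC)CC=O | intermediate (not isolated)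
19 | methyl (1E,5S,7R,8R,9R)-8-[3-(tert-butoxy)-3-oxoprop-1-en-2-yl]-7-[(tert-butyldimethylsilyl)oxy]-5-{[(tert-butyldimethylsilyl)oxy]methyl}-9-hydroxycyclodec-1-ene-1-carboxylate | C=C(C(=O)OC(C)(C)C)[C@H]1[C@H](O[Si](C)(C)C(C)(C)C)C[C@@H](CO[Si](C)(C)C(C)(C)C)CC/C=C(/C(=O)OC)C[C@H]1O | intermediate
20 | (2R)-2-methylbutanoic acid | CC[C@@H](C)C(=O)O | starting material
21 | methyl (1E,5S,7R,8R,9R)-8-[3-(tert-butoxy)-3-oxoprop-1-en-2-yl]-7-[(tert-butyldimethylsilyl)oxy]-5-{[(tert-butyldimethylsilyl)oxy]methyl}-9-{[(2R)-2-methylbutanoyl]oxy}cyclodec-1-ene-1-carboxylate | C=C(C(=O)OC(C)(C)C)[C@H]1[C@H](O[Si](C)(C)C(C)(C)C)C[C@@H](CO[Si](C)(C)C(C)(C)C)CC/C=C(/C(=O)OC)C[C@H]1OC(=O)[C@H](C)CC | intermediate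
22 | 2-[(1S,2R,4S,7E,10R)-2-hydroxy-4-(hydroxymethyl)-8-(methoxycarbonyl)-10-{[(2R)-2-methylbutanoyl]oxy}cyclodec-7-en-1-yl]prop-2-enoic acid | C=C(C(=O)O)[C@H]1[C@H](O)C[C@@H](CO)CC/C=C(/C(=O)OC)C[C@H]1OC(=O)[C@H](C)CC | intermediate (not isolated)
23 | CNP0141952.4, methyl (1(10)E,4S,6R,7S,8R)-15-hydroxy-8-{[(2R)-2-methylbutanoyl]oxy}germacra-1(10),11(13)-dien-12,6-olid-14-oate | C=C1C(=O)O[C@@H]2C[C@@H](CO)CC/C=C(/C(=O)OC)C[C@@H](OC(=O)[C@H](C)CC)[C@@H]12 | target

**Step count**
Total step count: 13. Longest linear sequence: 11 steps (steps 1–7 and 10–13; steps 8–9 make the metathesis partner).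

**Three steps most likely to fail, each with one fallback**

Step 11 (the proposed new electrochemical macrocyclisation; risks are oligomerisation, direct cathodic reduction of the bromide, and the wrong C7/C8 diastereomer). The fallback sets out from 17 and comes back at 19. It gives up electrocatalysis and delivers the electrons chemically in the classical stoichiometric chromium Barbier (Nozaki–Hiyama–Kishi-type) macrocyclisation, known for ten-membered germacrane rings: 17 is added by syringe pump to CrCl2 (10 equiv) in degassed DMF/THF at 25 °C to 2 mM, followed by aqueous work-up. It runs through the same allylchromium dichloride 18 and the same chair transition state and makes no new compound (F0).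

Step 10 (cross-metathesis of a hindered 2-substituted acrylate that carries an isomerisable aldehyde). The fallback sets out from 11 and comes back at 17, replacing metathesis by carbonyl olefination. OsO4 (cat.)/NaIO4 with 2,6-lutidine in dioxane/H2O cleaves only the electron-rich terminal alkene of 11 to the aldehyde tert-butyl (3RS,4R,6S)-4-[(tert-butyldimethylsilyl)oxy]-6-{[(tert-butyldimethylsilyl)oxy]methyl}-3-hydroxy-2-methylidene-9-oxononanoate F1. Wittig reaction of F1 with the stabilised ylide methyl 2-(triphenylphosphoranylidene)pent-4-enoate (toluene, 80 °C, E-selective) gives tert-butyl (3RS,4R,6S,9E)-4-[(tert-butyldimethylsilyl)oxy]-6-{[(tert-butyldimethylsilyl)oxy]methyl}-3-hydroxy-10-(methoxycarbonyl)-2-methylidenetrideca-9,12-dienoate F2. NBS/Me2S as in step 7 gives tert-butyl (2Z,4R,6S,9E)-2-(bromomethyl)-4-[(tert-butyldimethylsilyl)oxy]-6-{[(tert-butyldimethylsilyl)oxy]methyl}-10-(methoxycarbonyl)trideca-2,9,12-trienoate F3. A second OsO4/NaIO4 cleavage of the only monosubstituted alkene of F3 gives 17.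

Step 6 (slow Baylis–Hillman reaction of tert-butyl acrylate, with possible epimerisation of the α-silyloxy aldehyde by the amine). The fallback sets out from 9 and comes back at 11, using a preformed vinylmetal instead of amine catalysis. tert-Butyl propiolate is hydroaluminated with iBu2AlH and N-methylmorpholine N-oxide in THF at 0 °C to the vinylalane [1-(tert-butoxycarbonyl)ethenyl]bis(2-methylpropyl)aluminium F4. F4 adds to aldehyde 9 at −78 → 0 °C and gives 11 after aqueous work-up, without base and within hours.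

**Further compounds**
F0 | step 11 | none | none
F1 | step 10 | tert-butyl (3RS,4R,6S)-4-[(tert-butyldimethylsilyl)oxy]-6-{[(tert-butyldimethylsilyl)oxy]methyl}-3-hydroxy-2-methylidene-9-oxononanoate | C=C(C(=O)OC(C)(C)C)C(O)[C@H](O[Si](C)(C)C(C)(C)C)C[C@@H](CO[Si](C)(C)C(C)(C)C)CCC=O
F2 | step 10 | tert-butyl (3RS,4R,6S,9E)-4-[(tert-butyldimethylsilyl)oxy]-6-{[(tert-butyldimethylsilyl)oxy]methyl}-3-hydroxy-10-(methoxycarbonyl)-2-methylidenetrideca-9,12-dienoate | C=C(C(=O)OC(C)(C)C)C(O)[C@H](O[Si](C)(C)C(C)(C)C)C[C@@H](CO[Si](C)(C)C(C)(C)C)CC/C=C(/C(=O)OC)CC=C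
F3 | step 10 | tert-butyl (2Z,4R,6S,9E)-2-(bromomethyl)-4-[(tert-butyldimethylsilyl)oxy]-6-{[(tert-butyldimethylsilyl)oxy]methyl}-10-(methoxycarbonyl)trideca-2,9,12-trienoate | BrC/C(C(=O)OC(C)(C)C)=C\[C@H](O[Si](C)(C)C(C)(C)C)C[C@@H](CO[Si](C)(C)C(C)(C)C)CC/C=C(/C(=O)OC)CC=C
F4 | step 6 | [1-(tert-butoxycarbonyl)ethenyl]bis(2-methylpropyl)aluminium | C=C(C(=O)OC(C)(C)C)[Al](CC(C)C)CC(C)C
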